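**Retrosynthetic overview**
1. Target ⇒ diterpenoid acid + (R)-glycidyl acetate: the ester C–O bond is made last by opening the epoxide CH2 with the acid, which brings in the glycerol stereocentre untouched.
2. C1=C10 olefin and H-5 ⇒ 1-hydroxy-Δ5(10)-octalin by a reductive 1,3-transposition through a C–N bond (allylic diazene, loss of N2); the carbinol comes from CBS reduction of the ring-fusion enone.
3. Ring A (closed last) ⇒ cobalt-hydride radical cycloisomerisation of a ring B dienone (C4–C5 bond, new reaction); the dienone comes from carbonylative coupling of the ring B enol triflate with a C5 zinc reagent.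
4. Ring B (bought as 2-iodocyclohex-2-enone) ⇒ C8 and C9 by Cu-catalysed asymmetric conjugate methylation then enolate methylation; the side chain with C13 comes from monomethyl (R)-3-methylglutarate by Negishi coupling.

Assumption: halimane numbering is used (C4 gem-dimethyl, C5 ring-fusion CH, C8 CHMe, C9 quaternary, C1=C10 olefin, side chain C11–C16); the SMILES is read as 5S,8R,9R,13R with (S) at the glycerol carbon, and (R)-glycidyl acetate (the acetate of (S)-glycidol) is taken as a purchasable reagent.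

**Route**

Step 1
Reactants: 1 (3R)-5-methoxy-3-methyl-5-oxopentanoic acid (monomethyl (R)-3-methylglutarate)
Product: 2 methyl (3R)-5-hydroxy-3-methylpentanoate
Conditions: BH3·SMe2 (1.1 equiv), THF, 0 → 23 °C; aqueous work-up, used at once (lactonises on standing)
Reagents that add atoms: none
Why: Chemoselective borane reduction of a carboxylic acid beside a methyl ester; the C13 stereocentre is not touched.

Step 2
Reactants: 2 methyl (3R)-5-hydroxy-3-methylpentanoate
Product: 3 methyl (3S)-5-iodo-3-methylpentanoate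
Conditions: I2, PPh3, imidazole, CH2Cl2, 0 °C
Reagents that add atoms: iodine, II
Why: Appel-type iodination of the primary alcohol; the stereocentre is untouched and its label becomes S only because CH2CH2I now outranks CH2CO2Me.

Step 3
Reactants: 3 methyl (3S)-5-iodo-3-methylpentanoate; 4 2-iodocyclohex-2-en-1-one
Product: 6 methyl (3R)-3-methyl-5-(6-oxocyclohex-1-en-1-yl)pentanoate, via alkylzinc iodide 5 (not isolated)
Conditions: 3, Zn dust, LiCl, THF, 40 °C; then 4, Pd2(dba)3 (2.5 mol%), tri(2-furyl)phosphine (10 mol%), THF/DMF, 23 °C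
Reagents that add atoms: none
Why: Zinc insertion into the primary iodide tolerates the ester, and Negishi sp3–sp2 coupling with the α-iodoenone gives the 2-alkylcyclohexenone.

Step 4
Reactants: 6 methyl (3R)-3-methyl-5-(6-oxocyclohex-1-en-1-yl)pentanoate
Product: 9 methyl (3R)-5-[(1R,2R)-1,2-dimethyl-6-oxocyclohexyl]-3-methylpentanoate, via dimethylaluminium enolate 7 (not isolated), via lithium aluminate enolate 8 (not isolated)
Conditions: AlMe3 (1.4 equiv), Cu(O2CC4H3S) (copper thiophene-2-carboxylate, 2 mol%), BINOL-derived N,N-bis(1-phenylethyl)phosphoramidite (4 mol%, the enantiomer that gives the 6R enolate), Et2O, −30 °C; then MeLi (1.0 equiv per Al), THF, −78 °C; MeI (5 equiv), HMPA, −78 → 0 °C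
Reagents that add atoms: trimethylaluminium, C[Al](C)C; iodomethane, CI
Why: Cu-catalysed asymmetric conjugate addition sets C8 (R) under ligand control, and the ate-activated enolate is then C-methylated anti to the new C8 methyl, which makes C9 quaternary (R) with its methyl trans to the C8 methyl.

Step 5
Reactants: 9 methyl (3R)-5-[(1R,2R)-1,2-dimethyl-6-oxocyclohexyl]-3-methylpentanoate
Product: 11 methyl (3R)-5-[(1R,6R)-1,6-dimethyl-2-{[(trifluoromethyl)sulfonyl]oxy}cyclohex-2-en-1-yl]-3-methylpentanoate, via potassium enolate 10 (not isolated)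
Conditions: KN(SiMe3)2 (1.0 equiv), THF, −78 °C; then PhNTf2, −78 → 0 °C
Reagents that add atoms: N-phenylbis(trifluoromethanesulfonimide), O=S(=O)(N(c1ccccc1)S(=O)(=O)C(F)(F)F)C(F)(F)F
Why: Enol triflate formation; the ketone can enolise only toward C5 (C9 is quaternary) and is about five pKa units more acidic than the ester, so a single C5=C10 triflate forms.

Step 6
Reactants: 11 methyl (3R)-5-[(1R,6R)-1,6-dimethyl-2-{[(trifluoromethyl)sulfonyl]oxy}cyclohex-2-en-1-yl]-3-methylpentanoate; 12 4-bromo-2-methylbut-1-ene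
Product: 14 methyl (3R)-5-[(1R,6R)-1,6-dimethyl-2-(4-methylpent-4-enoyl)cyclohex-2-en-1-yl]-3-methylpentanoate, via homoallylzinc bromide 13 (not isolated)
Conditions: 12, Zn dust, LiCl, THF, 40 °C; then 11, Pd(PPh3)4 (5 mol%), CO (1 atm), THF/NMP, 50 °C
Reagents that add atoms: carbon monoxide, [C-]#[O+]
Why: Carbonylative Negishi coupling; CO inserts into the hindered alkenyl–palladium bond before transmetalation, so C1 enters as the ketone carbon of an alkyl alkenyl ketone.

Step 7
Reactants: 14 methyl (3R)-5-[(1R,6R)-1,6-dimethyl-2-(4-methylpent-4-enoyl)cyclohex-2-en-1-yl]-3-methylpentanoate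
Product: 15 methyl (3R)-3-methyl-5-[(1R,2R)-1,2,5,5-tetramethyl-8-oxo-1,2,3,4,5,6,7,8-octahydronaphthalen-1-yl]pentanoate
Conditions: Co(salen)Cl (5 mol%; salen = N,N′-bis(3,5-di-tert-butylsalicylidene)-1,2-cyclohexanediaminate), PhSiH3 (10 mol%), benzene, 23 °C, argon
Reagents that add atoms: none
Why: Proposed new method: cobalt hydride (from Co(salen)Cl and PhSiH3) transfers a hydrogen atom to the 1,1-disubstituted olefin, the tertiary C4 radical adds 6-endo to the enone β-carbon C5 (polarity-matched, whereas 5-exo attack at the fully substituted α-carbon is disfavoured), and the α-keto C10 radical returns its only β-hydrogen (H-5) to divalent cobalt, which regenerates Co–H and the conjugated tetrasubstituted enone, so ring A and the C4–C5 bond (with the gem-dimethyl group) form in a redox-neutral chain; the closest known reactions are Co(salen)-catalysed hydrogen-atom-transfer cycloisomerisation of dienes and Fe(acac)3/PhSiH3 reductive olefin–enone coupling.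

Step 8
Reactants: 15 methyl (3R)-3-methyl-5-[(1R,2R)-1,2,5,5-tetramethyl-8-oxo-1,2,3,4,5,6,7,8-octahydronaphthalen-1-yl]pentanoate
Product: 16 methyl (3R)-5-[(1R,2R,8R)-8-hydroxy-1,2,5,5-tetramethyl-1,2,3,4,5,6,7,8-octahydronaphthalen-1-yl]-3-methylpentanoate
Conditions: (S)-2-methyl-CBS-oxazaborolidine (20 mol%), catecholborane (1.5 equiv), toluene, −78 → −40 °C
Reagents that add atoms: none
Why: CBS reduction; with the alkenyl carbon as the large group the (S)-catalyst delivers hydride to give the 8R carbinol (as acetophenone gives the R alcohol), under catalyst control because the two C9 substituents shield both faces of the ketone almost equally.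

Step 9
Reactants: 16 methyl (3R)-5-[(1R,2R,8R)-8-hydroxy-1,2,5,5-tetramethyl-1,2,3,4,5,6,7,8-octahydronaphthalen-1-yl]-3-methylpentanoate
Product: 19 methyl (3R)-3-methyl-5-[(1R,2R,4aS)-1,2,5,5-tetramethyl-1,2,3,4,4a,5,6,7-octahydronaphthalen-1-yl]pentanoate, via sulfonylhydrazine adduct 17 (not isolated), via allylic diazene 18 (not isolated)
Conditions: PPh3, DEAD, 2-nitrobenzenesulfonylhydrazide, N-methylmorpholine, −30 °C; then 23 °C
Reagents that add atoms: none
Why: Myers reductive 1,3-transposition; Mitsunobu C–N bond formation inverts C1, loss of sulfinic acid gives the diazene, and its retro-ene loss of N2 delivers hydrogen to C5 on the face of the C–N bond, which sets C5 (4aS) and places the olefin at C1=C10 without choice.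

Step 10
Reactants: 19 methyl (3R)-3-methyl-5-[(1R,2R,4aS)-1,2,5,5-tetramethyl-1,2,3,4,4a,5,6,7-octahydronaphthalen-1-yl]pentanoate
Product: 20 (3R)-3-methyl-5-[(1R,2R,4aS)-1,2,5,5-tetramethyl-1,2,3,4,4a,5,6,7-octahydronaphthalen-1-yl]pentanoic acid
Conditions: LiOH, THF/MeOH/H2O, 23 °C; then 1 M HCl
Reagents that add atoms: lithium hydroxide, [Li+].[OH-]
Why: Saponification of the methyl ester; no stereocentre is α to the carboxyl group, so nothing epimerises.

Step 11
Reactants: 20 (3R)-3-methyl-5-[(1R,2R,4aS)-1,2,5,5-tetramethyl-1,2,3,4,4a,5,6,7-octahydronaphthalen-1-yl]pentanoic acid; 21 [(2R)-oxiran-2-yl]methyl acetate ((R)-glycidyl acetate)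
Product: 22 (2S)-3-(acetyloxy)-2-hydroxypropyl (3R)-3-methyl-5-[(1R,2R,4aS)-1,2,5,5-tetramethyl-1,2,3,4,4a,5,6,7-octahydronaphthalen-1-yl]pentanoate
Conditions: 21 (1.5 equiv), Co(salen)(OAc) from racemic ligand (5 mol%), i-Pr2NEt (1 equiv), tert-butyl methyl ether, 23 °C
Reagents that add atoms: none
Why: Co(salen)-catalysed acidolysis of a terminal epoxide; the carboxylate attacks the CH2 carbon (C–O bond formation), no bond to the stereocentre breaks, and it becomes the (S)-carbinol of the 1-acyl-3-acetyl glycerol while mild, near-neutral conditions limit acyl migration.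

**Compound list**
1 | (3R)-5-methoxy-3-methyl-5-oxopentanoic acid (monomethyl (R)-3-methylglutarate) | COC(=O)C[C@H](C)CC(=O)O | starting material
2 | methyl (3R)-5-hydroxy-3-methylpentanoate | COC(=O)C[C@H](C)CCO | intermediate
3 | methyl (3S)-5-iodo-3-methylpentanoate | COC(=O)C[C@H](C)CCI | intermediate
4 | 2-iodocyclohex-2-en-1-one | O=C1CCCC=C1I | starting material
5 | [(3S)-5-methoxy-3-methyl-5-oxopentyl]zinc iodide | COC(=O)C[C@H](C)CC[Zn]I | intermediate
6 | methyl (3R)-3-methyl-5-(6-oxocyclohex-1-en-1-yl)pentanoate | COC(=O)C[C@H](C)CCC1=CCCCC1=O | intermediate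
7 | methyl (3R)-5-{(6R)-2-[(dimethylalumanyl)oxy]-6-methylcyclohex-1-en-1-yl}-3-methylpentanoate | COC(=O)C[C@H](C)CCC1=C(O[Al](C)C)CCC[C@H]1C | intermediate
8 | lithium trimethylaluminate adduct of enolate 7 | COC(=O)C[C@H](C)CCC1=C(O[Al-](C)(C)C)CCC[C@H]1C.[Li+] | intermediate
9 | methyl (3R)-5-[(1R,2R)-1,2-dimethyl-6-oxocyclohexyl]-3-methylpentanoate | COC(=O)C[C@H](C)CC[C@@]1(C)C(=O)CCC[C@H]1C | intermediate
10 | potassium (5R,6R)-6-[(3R)-5-methoxy-3-methyl-5-oxopentyl]-5,6-dimethylcyclohex-1-en-1-olate | COC(=O)C[C@H](C)CC[C@@]1(C)C([O-])=CCC[C@H]1C.[K+] | intermediate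
11 | methyl (3R)-5-[(1R,6R)-1,6-dimethyl-2-{[(trifluoromethyl)sulfonyl]oxy}cyclohex-2-en-1-yl]-3-methylpentanoate | COC(=O)C[C@H](C)CC[C@@]1(C)C(OS(=O)(=O)C(F)(F)F)=CCC[C@H]1C | intermediate
12 | 4-bromo-2-methylbut-1-ene | C=C(C)CCBr | starting material
13 | (3-methylbut-3-en-1-yl)zinc bromide | C=C(C)CC[Zn]Br | intermediate
14 | methyl (3R)-5-[(1R,6R)-1,6-dimethyl-2-(4-methylpent-4-enoyl)cyclohex-2-en-1-yl]-3-methylpentanoate | COC(=O)C[C@H](C)CC[C@@]1(C)C(C(=O)CCC(C)=C)=CCC[C@H]1C | intermediate
15 | methyl (3R)-3-methyl-5-[(1R,2R)-1,2,5,5-tetramethyl-8-oxo-1,2,3,4,5,6,7,8-octahydronaphthalen-1-yl]pentanoate | COC(=O)C[C@H](C)CC[C@@]1(C)C2=C(CC[C@H]1C)C(C)(C)CCC2=O | intermediate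
16 | methyl (3R)-5-[(1R,2R,8R)-8-hydroxy-1,2,5,5-tetramethyl-1,2,3,4,5,6,7,8-octahydronaphthalen-1-yl]-3-methylpentanoate | COC(=O)C[C@H](C)CC[C@@]1(C)C2=C(CC[C@H]1C)C(C)(C)CC[C@H]2O | intermediate
17 | methyl (3R)-3-methyl-5-{(1R,2R,8S)-1,2,5,5-tetramethyl-8-[1-(2-nitrobenzenesulfonyl)hydrazin-1-yl]-1,2,3,4,5,6,7,8-octahydronaphthalen-1-yl}pentanoate | COC(=O)C[C@H](C)CC[C@@]1(C)C2=C(CC[C@H]1C)C(C)(C)CC[C@@H]2N(N)S(=O)(=O)c1ccccc1[N+](=O)[O-] | intermediate
18 | methyl (3R)-5-[(1R,2R,8S)-8-diazenyl-1,2,5,5-tetramethyl-1,2,3,4,5,6,7,8-octahydronaphthalen-1-yl]-3-methylpentanoate | COC(=O)C[C@H](C)CC[C@@]1(C)C2=C(CC[C@H]1C)C(C)(C)CC[C@@H]2N=N | intermediate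
19 | methyl (3R)-3-methyl-5-[(1R,2R,4aS)-1,2,5,5-tetramethyl-1,2,3,4,4a,5,6,7-octahydronaphthalen-1-yl]pentanoate | COC(=O)C[C@H](C)CC[C@@]1(C)C2=CCCC(C)(C)[C@@H]2CC[C@H]1C | intermediate
20 | (3R)-3-methyl-5-[(1R,2R,4aS)-1,2,5,5-tetramethyl-1,2,3,4,4a,5,6,7-octahydronaphthalen-1-yl]pentanoic acid | OC(=O)C[C@H](C)CC[C@@]1(C)C2=CCCC(C)(C)[C@@H]2CC[C@H]1C | intermediate
21 | [(2R)-oxiran-2-yl]methyl acetate ((R)-glycidyl acetate) | CC(=O)OC[C@H]1CO1 | starting material
22 | (2S)-3-(acetyloxy)-2-hydroxypropyl (3R)-3-methyl-5-[(1R,2R,4aS)-1,2,5,5-tetramethyl-1,2,3,4,4a,5,6,7-octahydronaphthalen-1-yl]pentanoate | CC(=O)OC[C@H](O)COC(=O)C[C@H](C)CC[C@@]1(C)C2=CCCC(C)(C)[C@@H]2CC[C@H]1C | target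

**Step count and risks**
Total steps: 11. Longest linear sequence: 11 (1 → 22); compounds 4, 12 and 21 are bought and enter at steps 3, 6 and 11.

The three steps most likely to fail:

The cobalt-hydride cycloisomerisation (step 7) is the least certain. The tertiary radical may simply return its hydrogen to cobalt (olefin isomerisation) or be reduced instead of closing the ring. The fallback uses known chemistry, sets out from 14 and comes back at 15. Markovnikov addition of HBr (HBr in AcOH, 0 °C) to the 1,1-disubstituted olefin gives the tertiary bromide methyl (3R)-5-[(1R,6R)-2-(4-bromo-4-methylpentanoyl)-1,6-dimethylcyclohex-2-en-1-yl]-3-methylpentanoate F1. A palladium-catalysed radical alkyl-Heck cyclisation (Pd(OAc)2, Xantphos, Cs2CO3, blue light, benzene, 23 °C) then forms the same C4–C5 bond in the 6-endo mode and restores the enone by β-hydride elimination, giving 15.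

The Mitsunobu/diazene transposition (step 9) may be slow at the hindered allylic carbinol or give diene by elimination. The fallback sets out from 16 and comes back at 19. Formylation (HCO2H, DCC, DMAP, CH2Cl2) gives the allylic formate methyl (3R)-5-[(1R,2R,8R)-8-(formyloxy)-1,2,5,5-tetramethyl-1,2,3,4,5,6,7,8-octahydronaphthalen-1-yl]-3-methylpentanoate F2. Tsuji–Mandai hydrogenolysis (Pd(OAc)2, n-Bu3P, dioxane, reflux) ionises the formate with inversion, loses CO2 and passes hydride from palladium to C5, anti to the original C–O bond. This gives the same 4aS centre and C1=C10 olefin, that is 19.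

The conjugate addition/methylation (step 4) needs the ate-complex methylation to beat attack of MeLi on the ester and O-methylation, and the enantioselectivity on this 2-alkyl enone is unproven. The fallback sets out from 6 and comes back at 9. The same conjugate addition is run, but enolate 7 is trapped with Me3SiOTf/Et3N and the silyl enol ether methyl (3R)-3-methyl-5-{(6R)-6-methyl-2-[(trimethylsilyl)oxy]cyclohex-1-en-1-yl}pentanoate F3 is isolated. Anhydrous benzyltrimethylammonium fluoride with MeI (THF, −78 → 0 °C) then releases a metal-free enolate that is C-methylated regiospecifically, again anti to the C8 methyl, to give 9.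

Further compounds
F1 | step 7 | methyl (3R)-5-[(1R,6R)-2-(4-bromo-4-methylpentanoyl)-1,6-dimethylcyclohex-2-en-1-yl]-3-methylpentanoate | COC(=O)C[C@H](C)CC[C@@]1(C)C(C(=O)CCC(C)(C)Br)=CCC[C@H]1C
F2 | step 9 | methyl (3R)-5-[(1R,2R,8R)-8-(formyloxy)-1,2,5,5-tetramethyl-1,2,3,4,5,6,7,8-octahydronaphthalen-1-yl]-3-methylpentanoate | COC(=O)C[C@H](C)CC[C@@]1(C)C2=C(CC[C@H]1C)C(C)(C)CC[C@H]2OC=O
F3 | step 4 | methyl (3R)-3-methyl-5-{(6R)-6-methyl-2-[(trimethylsilyl)oxy]cyclohex-1-en-1-yl}pentanoate | COC(=O)C[C@H](C)CCC1=C(O[Si](C)(C)C)CCC[C@H]1C
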